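**Retrosynthetic overview**
1. Butenolide (last ring): the lactone C–O bond comes from lactonisation of a (Z)-γ-hydroxy enoate, C3=C4 from a Z-selective Still–Gennari olefination, and C5–O with its (R) centre from a proline-catalysed α-aminoxylation of a γ,δ-unsaturated aldehyde.
2. Chain: the aldehyde comes from an allylic bromide and an acetaldehyde aza-enolate (the C–C bond next to C5); the bromide comes from SeO2 oxidation of the E-methyl group of a prenyl terminus, which fixes the E olefin.
3. Chromene C3=C4: ring-closing metathesis of a 2-vinylaryl (S)-linalyl ether.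
4. Key disconnection O1–C2: the quaternary chromene C2 (bearing O1, CH3, ring C3 and the chain CH2) is read as the tertiary terminus of a geranyl π-allyl, so a 2-vinylphenol and achiral geranyl methyl carbonate are joined by Pd-catalysed asymmetric allylic etherification, which sets (S)-C2.
5. Ring order: the pyran ring of the chromene (step 6), then the butenolide (step 12); the arene is bought.

Key step: step 5

**Assumptions and remarks**
- The enantiomer of the bis-amide diphosphine ligand that gives the (S) ether from the E-carbonate is the one used.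
- N-tert-Butylethanimine (11) is taken as a catalogue reagent; it is otherwise made from acetaldehyde and tert-butylamine.
- The 2H-chromenes 8 to 21 are kept from UV light, because photochemical ring opening to the o-quinone methide would erode C2.

**Route**

Step 1
Reactants: 1 methylhydroquinone (2-methylbenzene-1,4-diol)
Product: 2 4-{[tert-butyl(dimethyl)silyl]oxy}-2-methylphenol
Conditions: TBSCl (1.0 equiv), imidazole, DMF, 0 °C
Reagents that add atoms: tert-butyldimethylsilyl chloride, CC(C)(C)[Si](C)(C)Cl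
Why: Sterically controlled mono-silylation of a hydroquinone should take place at the 4-OH, which has two free ortho positions, in preference to the 1-OH next to the methyl group.

Step 2
Reactants: 2 4-{[tert-butyl(dimethyl)silyl]oxy}-2-methylphenol
Product: 3 5-{[tert-butyl(dimethyl)silyl]oxy}-2-hydroxy-3-methylbenzaldehyde
Conditions: MgCl2, Et3N, (CH2O)n, MeCN, reflux; aq. HCl work-up
Reagents that add atoms: paraformaldehyde (formaldehyde), C=O
Why: Magnesium-phenoxide-directed ortho-formylation (Casnati–Skattebøl type) delivers formaldehyde to the only free position ortho to the free OH, and a second equivalent of formaldehyde oxidises the hydroxymethyl intermediate to the aldehyde.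

Step 3
Reactants: 3 5-{[tert-butyl(dimethyl)silyl]oxy}-2-hydroxy-3-methylbenzaldehyde
Product: 4 4-{[tert-butyl(dimethyl)silyl]oxy}-2-ethenyl-6-methylphenol
Conditions: Ph3PCH3Br (2.5 equiv), KHMDS (2.4 equiv), THF, 0 °C → rt
Reagents that add atoms: methyltriphenylphosphonium bromide, C[P+](c1ccccc1)(c1ccccc1)c1ccccc1.[Br-]
Why: Wittig methylenation of the salicylaldehyde with excess ylide (one equivalent is held by the phenol) should give the o-vinylphenol that later serves as the metathesis partner.

Step 4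
Reactants: 5 geraniol
Product: 6 geranyl methyl carbonate [(2E)-3,7-dimethylocta-2,6-dien-1-yl methyl carbonate]
Conditions: ClCO2Me, pyridine, CH2Cl2, 0 °C
Reagents that add atoms: methyl chloroformate, COC(=O)Cl
Why: O-Acylation of the primary allylic alcohol gives the ionisable carbonate and leaves the E geometry of C2=C3 untouched, which later encodes the configuration at chromene C2.

Step 5
Reactants: 4 4-{[tert-butyl(dimethyl)silyl]oxy}-2-ethenyl-6-methylphenol; 6 geranyl methyl carbonate
Product: 7 tert-butyl(4-{[(3S)-3,7-dimethylocta-1,6-dien-3-yl]oxy}-3-ethenyl-5-methylphenoxy)dimethylsilane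
Conditions: Pd2(dba)3·CHCl3 (1 mol%), trans-DACH-phenyl bis(2-diphenylphosphinobenzamide) ligand (3 mol%, the enantiomer that leads to the (S) ether), CH2Cl2, rt
Reagents that add atoms: none
Why: Tsuji–Trost asymmetric allylic etherification: Pd(0) ionises 6 to CO2, methoxide (which deprotonates 4) and a 1,1-disubstituted π-allyl complex, and the phenoxide attacks the fully substituted terminus anti to palladium, forming the bond that becomes O1–C2 of the chromene; the closest precedent is the branched-selective coupling of phenols with geranyl- and prenyl-type carbonates under this ligand class. No ring is closed here (the pyran ring follows in step 6); the step joins arene and terpenoid and sets the only quaternary stereocentre. The configuration is controlled by the chiral ligand: the two π-allyl complexes that differ in the allyl face bound to Pd interconvert through the η1 species at the CH2 terminus and are funnelled through the faster-reacting one, while the E geometry of 6 fixes methyl as anti and homoprenyl as syn and cannot scramble, since that would need a tertiary σ-Pd species. The step needs branched over linear attack, which this ligand class imposes on O-nucleophiles (the linear ether is the thermodynamic product, so the reaction is stopped at full conversion), O- over C-allylation, which the blocked ortho and para positions of 4 secure, and face selectivity, for which ligand enantiomer and olefin geometry are two independent handles.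

Step 6
Reactants: 7 tert-butyl(4-{[(3S)-3,7-dimethylocta-1,6-dien-3-yl]oxy}-3-ethenyl-5-methylphenoxy)dimethylsilane
Product: 8 tert-butyl{[(2S)-2,8-dimethyl-2-(4-methylpent-3-en-1-yl)-2H-chromen-6-yl]oxy}dimethylsilane
Conditions: (H2IMes)(PCy3)Cl2Ru=CHPh (3 mol%), CH2Cl2 (0.01 M), 40 °C
Reagents that add atoms: none
Why: Ring-closing olefin metathesis: the catalyst should load on the styrene, and the benzylidene should close the six-membered pyran ring onto the neighbouring vinyl group with loss of ethylene faster than the catalyst can reach the hindered vinyl group first, which the competing cyclopentene closure with the chain olefin would require; C2 is not touched.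

Step 7
Reactants: 8 tert-butyl{[(2S)-2,8-dimethyl-2-(4-methylpent-3-en-1-yl)-2H-chromen-6-yl]oxy}dimethylsilane
Product: 9 (2E)-5-[(2S)-6-{[tert-butyl(dimethyl)silyl]oxy}-2,8-dimethyl-2H-chromen-2-yl]-2-methylpent-2-en-1-ol
Conditions: SeO2 (0.3 equiv), t-BuOOH, salicylic acid (cat.), CH2Cl2, rt
Reagents that add atoms: tert-butyl hydroperoxide, CC(C)(C)OO
Why: Catalytic SeO2 allylic oxidation (ene reaction, then [2,3]-sigmatropic shift) is selective for the E-methyl group of a terminal trisubstituted olefin, which fixes the E geometry of the central olefin; the chromene olefin has no allylic C–H.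

Step 8
Reactants: 9 (2E)-5-[(2S)-6-{[tert-butyl(dimethyl)silyl]oxy}-2,8-dimethyl-2H-chromen-2-yl]-2-methylpent-2-en-1-ol
Product: 10 {[(2S)-2-[(3E)-5-bromo-4-methylpent-3-en-1-yl]-2,8-dimethyl-2H-chromen-6-yl]oxy}(tert-butyl)dimethylsilane
Conditions: CBr4, PPh3, CH2Cl2, 0 °C
Reagents that add atoms: carbon tetrabromide, BrC(Br)(Br)Br
Why: The Appel reaction converts the primary allylic alcohol into the bromide under near-neutral conditions without allylic transposition.

Step 9
Reactants: 10 {[(2S)-2-[(3E)-5-bromo-4-methylpent-3-en-1-yl]-2,8-dimethyl-2H-chromen-6-yl]oxy}(tert-butyl)dimethylsilane; 11 N-tert-butylethanimine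
Product: 13 (4E)-7-[(2S)-6-{[tert-butyl(dimethyl)silyl]oxy}-2,8-dimethyl-2H-chromen-2-yl]-4-methylhept-4-enal, via N-tert-butyl imine of this aldehyde 12 (not isolated)
Conditions: 11, LDA, THF, −78 → 0 °C; 10, −78 °C → rt; aq. oxalic acid, rt
Reagents that add atoms: water, O
Why: Aza-enolate (metalloenamine) alkylation by SN2 at the primary allylic carbon adds the two carbons that become C5 and C4 of the butenolide, and mild aqueous acid hydrolyses the imine to the aldehyde.

Step 10
Reactants: 14 methyl bis(2,2,2-trifluoroethyl)phosphonoacetate; 15 5-bromo-2-methylpent-2-ene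
Product: 16 methyl 2-[bis(2,2,2-trifluoroethoxy)phosphoryl]-6-methylhept-5-enoate
Conditions: NaH, DMF, 0 °C; then 15, NaI (cat.), 50 °C
Reagents that add atoms: none
Why: C-Alkylation of the sodium phosphonoacetate with the homoallylic bromide (iodide catalysis) places the future C3 side chain on the Still–Gennari reagent.

Step 11
Reactants: 13 (4E)-7-[(2S)-6-{[tert-butyl(dimethyl)silyl]oxy}-2,8-dimethyl-2H-chromen-2-yl]-4-methylhept-4-enal; 16 methyl 2-[bis(2,2,2-trifluoroethoxy)phosphoryl]-6-methylhept-5-enoate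
Product: 18 methyl (2Z,4R,6E)-9-[(2S)-6-{[tert-butyl(dimethyl)silyl]oxy}-2,8-dimethyl-2H-chromen-2-yl]-6-methyl-2-(4-methylpent-3-en-1-yl)-4-[(phenylamino)oxy]nona-2,6-dienoate, via (2R)-2-[(phenylamino)oxy] aldehyde 17 (not isolated)
Conditions: PhNO, L-proline (20 mol%), MeCN, −20 °C; then added to 16, KHMDS, 18-crown-6, THF, −78 °C
Reagents that add atoms: nitrosobenzene, O=Nc1ccccc1
Why: Proline-catalysed α-aminoxylation delivers the nitroso oxygen to the enamine face that carries the carboxylic acid (hydrogen bond to N), which with L-proline should give the (R) centre that becomes C5, and the labile aldehyde is trapped at once by Still–Gennari olefination, whose kinetic control gives the (Z)-trisubstituted enoate.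

Step 12
Reactants: 18 methyl (2Z,4R,6E)-9-[(2S)-6-{[tert-butyl(dimethyl)silyl]oxy}-2,8-dimethyl-2H-chromen-2-yl]-6-methyl-2-(4-methylpent-3-en-1-yl)-4-[(phenylamino)oxy]nona-2,6-dienoate
Product: 20 O-TBS-tuberatolide B [(5R)-5-{(2E)-5-[(2S)-6-{[tert-butyl(dimethyl)silyl]oxy}-2,8-dimethyl-2H-chromen-2-yl]-2-methylpent-2-en-1-yl}-3-(4-methylpent-3-en-1-yl)furan-2(5H)-one], via (Z)-4-hydroxy enoate 19 (not isolated)
Conditions: Zn dust, AcOH–THF, rt, then 40 °C
Reagents that add atoms: none
Why: Reductive N–O cleavage by zinc in acetic acid frees the γ-hydroxy (Z)-enoate, which lactonises under the acidic conditions to the butenolide without change at C5; any E-enoate cannot cyclise and is removed here.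

Step 13
Reactants: 20 O-TBS-tuberatolide B
Product: 21 tuberatolide B
Conditions: TBAF, AcOH (1:1), THF, 0 °C
Reagents that add atoms: none
Why: Fluoride desilylation cleaves the aryl silyl ether, and the acetic acid buffer keeps the medium from epimerising the base-sensitive C5–H of the butenolide.

**Compound list**
1 | methylhydroquinone (2-methylbenzene-1,4-diol) | Cc1cc(O)ccc1O | starting material
2 | 4-{[tert-butyl(dimethyl)silyl]oxy}-2-methylphenol | Cc1cc(O[Si](C)(C)C(C)(C)C)ccc1O | intermediate
3 | 5-{[tert-butyl(dimethyl)silyl]oxy}-2-hydroxy-3-methylbenzaldehyde | Cc1cc(O[Si](C)(C)C(C)(C)C)cc(C=O)c1O | intermediate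
4 | 4-{[tert-butyl(dimethyl)silyl]oxy}-2-ethenyl-6-methylphenol | C=Cc1cc(O[Si](C)(C)C(C)(C)C)cc(C)c1O | intermediate
5 | geraniol | CC(C)=CCC/C(C)=C/CO | starting material
6 | geranyl methyl carbonate | COC(=O)OC/C=C(\C)CCC=C(C)C | intermediate
7 | tert-butyl(4-{[(3S)-3,7-dimethylocta-1,6-dien-3-yl]oxy}-3-ethenyl-5-methylphenoxy)dimethylsilane | CC(C)=CCC[C@@](C)(C=C)Oc1c(C)cc(O[Si](C)(C)C(C)(C)C)cc1C=C | intermediate
8 | tert-butyl{[(2S)-2,8-dimethyl-2-(4-methylpent-3-en-1-yl)-2H-chromen-6-yl]oxy}dimethylsilane | CC(C)=CCC[C@@]1(C)C=Cc2cc(O[Si](C)(C)C(C)(C)C)cc(C)c2O1 | intermediate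
9 | (2E)-5-[(2S)-6-{[tert-butyl(dimethyl)silyl]oxy}-2,8-dimethyl-2H-chromen-2-yl]-2-methylpent-2-en-1-ol | OC/C(C)=C/CC[C@@]1(C)C=Cc2cc(O[Si](C)(C)C(C)(C)C)cc(C)c2O1 | intermediate
10 | {[(2S)-2-[(3E)-5-bromo-4-methylpent-3-en-1-yl]-2,8-dimethyl-2H-chromen-6-yl]oxy}(tert-butyl)dimethylsilane | BrC/C(C)=C/CC[C@@]1(C)C=Cc2cc(O[Si](C)(C)C(C)(C)C)cc(C)c2O1 | intermediate
11 | N-tert-butylethanimine | CC=NC(C)(C)C | starting material
12 | N-tert-butyl imine of aldehyde 13 | CC(C)(C)N=CCC/C(C)=C/CC[C@@]1(C)C=Cc2cc(O[Si](C)(C)C(C)(C)C)cc(C)c2O1 | intermediate (not isolated)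
13 | (4E)-7-[(2S)-6-{[tert-butyl(dimethyl)silyl]oxy}-2,8-dimethyl-2H-chromen-2-yl]-4-methylhept-4-enal | O=CCC/C(C)=C/CC[C@@]1(C)C=Cc2cc(O[Si](C)(C)C(C)(C)C)cc(C)c2O1 | intermediate
14 | methyl bis(2,2,2-trifluoroethyl)phosphonoacetate | COC(=O)CP(=O)(OCC(F)(F)F)OCC(F)(F)F | starting material
15 | 5-bromo-2-methylpent-2-ene | CC(C)=CCCBr | starting material
16 | methyl 2-[bis(2,2,2-trifluoroethoxy)phosphoryl]-6-methylhept-5-enoate | COC(=O)C(CCC=C(C)C)P(=O)(OCC(F)(F)F)OCC(F)(F)F | intermediate
17 | (2R,4E)-7-[(2S)-6-{[tert-butyl(dimethyl)silyl]oxy}-2,8-dimethyl-2H-chromen-2-yl]-4-methyl-2-[(phenylamino)oxy]hept-4-enal | O=C[C@H](ONc1ccccc1)C/C(C)=C/CC[C@@]2(C)C=Cc3cc(O[Si](C)(C)C(C)(C)C)cc(C)c3O2 | intermediate (not isolated)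
18 | methyl (2Z,4R,6E)-9-[(2S)-6-{[tert-butyl(dimethyl)silyl]oxy}-2,8-dimethyl-2H-chromen-2-yl]-6-methyl-2-(4-methylpent-3-en-1-yl)-4-[(phenylamino)oxy]nona-2,6-dienoate | COC(=O)/C(CCC=C(C)C)=C\[C@H](ONc1ccccc1)C/C(C)=C/CC[C@@]2(C)C=Cc3cc(O[Si](C)(C)C(C)(C)C)cc(C)c3O2 | intermediate
19 | methyl (2Z,4R,6E)-9-[(2S)-6-{[tert-butyl(dimethyl)silyl]oxy}-2,8-dimethyl-2H-chromen-2-yl]-4-hydroxy-6-methyl-2-(4-methylpent-3-en-1-yl)nona-2,6-dienoate | COC(=O)/C(CCC=C(C)C)=C\[C@H](O)C/C(C)=C/CC[C@@]1(C)C=Cc2cc(O[Si](C)(C)C(C)(C)C)cc(C)c2O1 | intermediate (not isolated)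
20 | O-TBS-tuberatolide B | CC(C)=CCCC1=C[C@@H](C/C(C)=C/CC[C@@]2(C)C=Cc3cc(O[Si](C)(C)C(C)(C)C)cc(C)c3O2)OC1=O | intermediate
21 | tuberatolide B [(5R)-5-{(2E)-5-[(2S)-6-hydroxy-2,8-dimethyl-2H-chromen-2-yl]-2-methylpent-2-en-1-yl}-3-(4-methylpent-3-en-1-yl)furan-2(5H)-one] | CC(C)=CCCC1=C[C@@H](C/C(C)=C/CC[C@@]2(C)C=Cc3cc(O)cc(C)c3O2)OC1=O | target

**Step count**
Total: 13 steps. Longest linear sequence: 11 steps (1, 2, 3, 5, 6, 7, 8, 9, 11, 12, 13).

**Steps most likely to fail**

Step 5. The hindered 2,6-disubstituted phenoxide may attack the CH2 terminus of the π-allyl (linear geranyl ether), or face discrimination may be incomplete; the latter would leave a diastereomer of the target that cannot be separated later. The fallback sets out from 4 and replaces enantioselective catalysis by a stereospecific substitution on a chiral-pool carbonate. (S)-Linalool F1 is acylated (n-BuLi, ClCO2Me, THF, −78 °C) to (S)-linalyl methyl carbonate F2. F2 is coupled with the sodium phenoxide of 4 under rhodium catalysis (RhCl(PPh3)3, P(OMe)3, THF). This reaction type is known for secondary carbonates with ortho-disubstituted phenoxides and for tertiary carbonates with carbon nucleophiles, where it is branched-selective and proceeds with retention; the tertiary O-arylation itself is an extension. The route is rejoined at 7.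

Step 6. The ruthenium carbene may engage the chain olefin together with the quaternary vinyl group (cyclopentene closure with loss of the chain), or rest as an unreactive alkoxy-chelated benzylidene. The fallback sets out from 2 and 6 and closes the ring through the C4–C4a bond instead. Ortho-bromination of 2 (NBS, CH2Cl2, 0 °C) gives 2-bromo-4-{[tert-butyl(dimethyl)silyl]oxy}-6-methylphenol F3. Etherification of F3 with 6 under the conditions of step 5 gives the bromoaryl (S)-linalyl ether F4. Chemoselective hydroboration of the vinyl group of F4 (9-BBN, THF) and intramolecular B-alkyl Suzuki coupling (PdCl2(dppf), K3PO4, DMF–H2O, 60 °C) give the (S)-chroman F5. Dehydrogenation with DDQ (dioxane, reflux) rejoins the route at 8.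

Step 11. The α-aminooxy aldehyde may oligomerise or epimerise before it is olefinated, nitrosobenzene may react with the chain olefin in an ene reaction, or the Z selectivity may erode. The fallback sets out from 10 and sets C5 by auxiliary-controlled glycolate alkylation. (4S)-4-Benzyl-3-{[(4-methoxybenzyl)oxy]acetyl}-1,3-oxazolidin-2-one F6 is prepared by N-acylation of (S)-4-benzyloxazolidin-2-one with [(4-methoxybenzyl)oxy]acetyl chloride. Its sodium enolate (NaHMDS, THF, −78 °C) is alkylated by 10 on the face away from the benzyl group to give the (2R)-alkylated imide F7. LiBH4 gives the primary alcohol F8, Dess–Martin oxidation gives the α-PMB-oxy aldehyde F9, and Still–Gennari olefination with 16 gives the PMB-protected (Z)-enoate F10. DDQ (CH2Cl2, pH 7 buffer) removes the PMB group to give 19, which lactonises, and the route is rejoined at 20.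

**Further compounds**
F1 | step 5 | (S)-linalool [(3S)-3,7-dimethylocta-1,6-dien-3-ol] | CC(C)=CCC[C@@](C)(C=C)O
F2 | step 5 | (S)-linalyl methyl carbonate | CC(C)=CCC[C@@](C)(C=C)OC(=O)OC
F3 | step 6 | 2-bromo-4-{[tert-butyl(dimethyl)silyl]oxy}-6-methylphenol | Cc1cc(O[Si](C)(C)C(C)(C)C)cc(Br)c1O
F4 | step 6 | (3-bromo-4-{[(3S)-3,7-dimethylocta-1,6-dien-3-yl]oxy}-5-methylphenoxy)(tert-butyl)dimethylsilane | CC(C)=CCC[C@@](C)(C=C)Oc1c(C)cc(O[Si](C)(C)C(C)(C)C)cc1Br
F5 | step 6 | tert-butyl{[(2S)-2,8-dimethyl-2-(4-methylpent-3-en-1-yl)-3,4-dihydro-2H-chromen-6-yl]oxy}dimethylsilane | CC(C)=CCC[C@@]1(C)CCc2cc(O[Si](C)(C)C(C)(C)C)cc(C)c2O1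
F6 | step 11 | (4S)-4-benzyl-3-{[(4-methoxybenzyl)oxy]acetyl}-1,3-oxazolidin-2-one | COc1ccc(COCC(=O)N2C(=O)OC[C@@H]2Cc3ccccc3)cc1
F7 | step 11 | (4S)-4-benzyl-3-{(2R,4E)-7-[(2S)-6-{[tert-butyl(dimethyl)silyl]oxy}-2,8-dimethyl-2H-chromen-2-yl]-2-[(4-methoxybenzyl)oxy]-4-methylhept-4-enoyl}-1,3-oxazolidin-2-one | COc1ccc(CO[C@H](C/C(C)=C/CC[C@@]2(C)C=Cc3cc(O[Si](C)(C)C(C)(C)C)cc(C)c3O2)C(=O)N4C(=O)OC[C@@H]4Cc5ccccc5)cc1
F8 | step 11 | (2R,4E)-7-[(2S)-6-{[tert-butyl(dimethyl)silyl]oxy}-2,8-dimethyl-2H-chromen-2-yl]-2-[(4-methoxybenzyl)oxy]-4-methylhept-4-en-1-ol | COc1ccc(CO[C@H](C/C(C)=C/CC[C@@]2(C)C=Cc3cc(O[Si](C)(C)C(C)(C)C)cc(C)c3O2)CO)cc1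
F9 | step 11 | (2R,4E)-7-[(2S)-6-{[tert-butyl(dimethyl)silyl]oxy}-2,8-dimethyl-2H-chromen-2-yl]-2-[(4-methoxybenzyl)oxy]-4-methylhept-4-enal | COc1ccc(CO[C@H](C/C(C)=C/CC[C@@]2(C)C=Cc3cc(O[Si](C)(C)C(C)(C)C)cc(C)c3O2)C=O)cc1
F10 | step 11 | methyl (2Z,4R,6E)-9-[(2S)-6-{[tert-butyl(dimethyl)silyl]oxy}-2,8-dimethyl-2H-chromen-2-yl]-4-[(4-methoxybenzyl)oxy]-6-methyl-2-(4-methylpent-3-en-1-yl)nona-2,6-dienoate | COc1ccc(CO[C@H](C/C(C)=C/CC[C@@]2(C)C=Cc3cc(O[Si](C)(C)C(C)(C)C)cc(C)c3O2)/C=C(/CCC=C(C)C)C(=O)OC)cc1
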